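**Plan**
- Retrosynthesis (labdane numbering): cut C13=C14 (cross-metathesis) and C11–C12 (allylboration), then C9=C11 (methylenation of a C9 ketone, followed by hydroboration), then ring A at C2–C3 and C4–C5, and last C10–C1 (Michael addition to 2-methylcyclohexane-1,3-dione).
- Enabling feature: in ring A the oxygenated C3 and the gem-dimethyl C4 form an isobutyrate unit (acyl carbon C3, α-carbon C4) lodged between C2, which can carry a removable ester, and C5, which can be the sp2 carbon of an alkenyl triflate made from a ketone next to quaternary C10.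
- Forward: ring B first (C10 quaternary), then ring A by palladium enolate coupling at C5 followed in the same flask by Dieckmann closure of C2 onto C3, then the ring fusion, then the C8 methyl, the C7=C8 bond and C11 on ring B, then the C12–C16 chain.
- Stereochemistry: C10 from enantiotopic-group-selective yeast reduction of the prochiral dione; C3 by hydride delivery; C5 by hydrogenation anti to the C10 methyl; C9 by hydroboration anti to the C10 methyl; C11 by catalyst-controlled allylboration; 13E by cross-metathesis.
- Helpers: the tert-butyl ester on C2 (removed in step 6) and the benzyl ether on C9 (removed in step 9).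

Key step: step 5

Assumption: the yeast reduction of 3 follows the established (2S,3S) course of 2-alkyl-2-methylcyclohexane-1,3-diones; the configuration of the carbinol carbon C9 does not matter because it is oxidised in step 10. Labdane numbering is used for all intermediates (ring A = C1–C5 and C10, ring B = C5–C10).

**Step 1**
Reactants: 1 2-methylcyclohexane-1,3-dione; 2 tert-butyl acrylate
Product: 3 tert-butyl 3-(1-methyl-2,6-dioxocyclohexyl)propanoate
Conditions: Et3N (cat.), MeCN, 60 °C
Reagents that add atoms: none
Why: Michael addition of the stabilised carbanion of the 1,3-dione to the acrylate builds the quaternary carbon that becomes C10, still prochiral because the two carbonyls are enantiotopic.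

**Step 2**
Reactants: 3 tert-butyl 3-(1-methyl-2,6-dioxocyclohexyl)propanoate
Product: 4 tert-butyl 3-[(1S,2S)-2-hydroxy-1-methyl-6-oxocyclohexyl]propanoate
Conditions: baker's yeast, sucrose, H2O, 30 °C
Reagents that add atoms: none
Why: Enantiotopic-group-selective carbonyl reduction by the yeast oxidoreductases should reduce one carbonyl only and so fix the absolute configuration of C10, while the tert-butyl ester resists lactonisation onto the new hydroxyl.

**Step 3**
Reactants: 4 tert-butyl 3-[(1S,2S)-2-hydroxy-1-methyl-6-oxocyclohexyl]propanoate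
Product: 5 tert-butyl 3-[(1S,2S)-2-benzyloxy-1-methyl-6-oxocyclohexyl]propanoate
Conditions: 2-benzyloxy-1-methylpyridinium triflate, MgO, PhCF3, 85 °C
Reagents that add atoms: 2-benzyloxy-1-methylpyridinium triflate, C[n+]1ccccc1OCc1ccccc1.[O-]S(=O)(=O)C(F)(F)F
Why: O-Benzylation by benzyl transfer from the pyridinium salt under neutral conditions protects the C9 hydroxyl without exposing the β-hydroxy ketone to base and retro-aldol opening.

**Step 4**
Reactants: 5 tert-butyl 3-[(1S,2S)-2-benzyloxy-1-methyl-6-oxocyclohexyl]propanoate
Product: 7 tert-butyl 3-[(1S,6S)-6-benzyloxy-1-methyl-2-(trifluoromethylsulfonyloxy)cyclohex-2-en-1-yl]propanoate, via potassium enolate 6 (not isolated)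
Conditions: KN(SiMe3)2, THF, −78 °C; then PhNTf2, −78 °C to 0 °C
Reagents that add atoms: N-phenylbis(trifluoromethanesulfonimide), O=S(=O)(N(c1ccccc1)S(=O)(=O)C(F)(F)F)C(F)(F)F
Why: Enolate O-sulfonylation: with C10 quaternary the ketone can enolise only toward C6, so a single alkenyl triflate should form and C5 becomes an sp2 electrophile.

**Step 5**
Reactants: 7 alkenyl triflate (C5–OTf, C5=C6); 8 methyl 2-bromo-2-methylpropanoate
Product: 11 tert-butyl 9-benzyloxy-4,4,10-trimethyl-3-oxo-Δ5-octalin-2-carboxylate (bicyclic β-keto ester; C2 epimers and enol), via zinc enolate 9 (not isolated), via coupled diester 10 (not isolated)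
Conditions: 8, Zn, THF, 40 °C; then 7, Pd2(dba)3, P(t-Bu)3, LiCl, THF, 60 °C; then KOt-Bu, THF, 0 °C to rt; aq. NH4Cl
Reagents that add atoms: none
Why: Oxidative addition of the zerovalent palladium catalyst into the C5–O bond of 7, transmetalation with the C-bound zinc enolate 9 and reductive elimination join the fully substituted C4 to the neopentyl sp2 carbon C5 (diester 10); KOt-Bu then removes the only acidic hydrogen left, at C2 next to the tert-butyl ester, and that enolate adds to the C3 methyl ester and expels methoxide. The closest known reaction types are the palladium-catalysed α-alkenylation of Reformatsky-type zinc ester enolates with alkenyl halides and triflates, and the Dieckmann condensation. Ring A closes in the second event by a 6-(enolexo)-exo-trig attack of C2 on C3; the first event closes no ring. No lasting stereocentre is formed: C2 is epimerisable and is lost with the ester, and C5 is kept sp2 on purpose so that its hydrogen can be delivered later anti to the C10 methyl. The step needs chemoselectivity and a single direction of condensation, and the substrate secures both: the zinc enolate tolerates both esters, C4 carries no hydrogen so it can neither enolise nor couple twice, the C2 enolate can reach only C3 through a six-membered transition state, and formation of the stabilised β-keto ester enolate of 11 should pull the sequence to completion.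

**Step 6**
Reactants: 11 bicyclic β-keto ester
Product: 12 9-benzyloxy-4,4,10-trimethyl-Δ5-octalin-3-one
Conditions: TsOH·H2O (cat.), toluene, 110 °C
Reagents that add atoms: none
Why: Acid-promoted loss of 2-methylpropene from the tert-butyl ester and decarboxylation of the resulting β-keto acid remove the activating group at C2, and the C5=C6 bond cannot move into conjugation because C4 is quaternary.

**Step 7**
Reactants: 12 9-benzyloxy-4,4,10-trimethyl-Δ5-octalin-3-one
Product: 13 (3R)-9-benzyloxy-4,4,10-trimethyl-Δ5-octalin-3-ol (3-OH cis to the C10 methyl)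
Conditions: NaBH4, MeOH, −20 °C
Reagents that add atoms: none
Why: Borohydride reduction of the neopentyl ketone by axial hydride delivery from the face opposite the axial C4 methyl and the C10 methyl should give the equatorial alcohol, as with 4,4-dimethyl-3-keto triterpenoids, and so set C3.

**Step 8**
Reactants: 13 (3R)-9-benzyloxy-4,4,10-trimethyl-Δ5-octalin-3-ol
Product: 14 (3R)-9-benzyloxy-4,4,10-trimethyl-Δ5-octalin-3-yl acetate
Conditions: Ac2O, pyridine, DMAP, rt
Reagents that add atoms: acetic anhydride, CC(=O)OC(C)=O
Why: DMAP-catalysed acylation installs the C3 acetate of the target at this point, where it also serves as the protecting group for the rest of the route.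

**Step 9**
Reactants: 14 (3R)-9-benzyloxy-4,4,10-trimethyl-Δ5-octalin-3-yl acetate
Product: 15 3-acetoxy-4,4,10-trimethyl-trans-decalin-9-ol (H5 trans to the C10 methyl, 3-OAc cis to it, 9-OH trans to it)
Conditions: H2 (4 atm), Pd/C, EtOAc–AcOH, rt
Reagents that add atoms: none
Why: Heterogeneous hydrogenation should add hydrogen to the C5=C6 bond from the face opposite the axial methyls on C10 and C4, which gives the trans ring fusion and sets C5, while the benzyl ether is cleaved by hydrogenolysis.

**Step 10**
Reactants: 15 3-acetoxy-4,4,10-trimethyl-trans-decalin-9-ol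
Product: 16 3-acetoxy-4,4,10-trimethyl-trans-decalin-9-one
Conditions: Dess–Martin periodinane, NaHCO3, CH2Cl2, rt
Reagents that add atoms: none
Why: Dess–Martin oxidation of the hindered secondary alcohol gives the C9 ketone under buffered conditions that leave the acetate untouched.

**Step 11**
Reactants: 16 3-acetoxy-4,4,10-trimethyl-trans-decalin-9-one
Product: 17 3-acetoxy-4,4,10-trimethyl-8-methylene-trans-decalin-9-one
Conditions: (CH2O)n, N-methylanilinium trifluoroacetate, THF, reflux
Reagents that add atoms: formaldehyde (as paraformaldehyde), C=O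
Why: Mannich-type α-methylenation: the ketone can enolise only toward C8, so the formaldehyde carbon, the future C8 methyl, is attached there.

**Step 12**
Reactants: 17 3-acetoxy-4,4,10-trimethyl-8-methylene-trans-decalin-9-one
Product: 18 3-acetoxy-4,4,8,10-tetramethyl-trans-octal-7-en-9-one (2-methyl enone, C7=C8)
Conditions: RhCl3·3H2O (cat.), EtOH, 80 °C
Reagents that add atoms: none
Why: Metal hydride-mediated alkene isomerisation should move the exocyclic double bond into the ring to give the more stable trisubstituted conjugated enone, which places the C7=C8 bond and the C8 methyl.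

**Step 13**
Reactants: 18 3-acetoxy-4,4,8,10-tetramethyl-trans-octal-7-en-9-one
Product: 19 3-acetoxy-4,4,8,10-tetramethyl-9-methylene-trans-octal-7-ene (7,9(11)-diene)
Conditions: Zn, CH2Br2, TiCl4, THF–CH2Cl2, 0 °C to rt
Reagents that add atoms: dibromomethane, BrCBr
Why: Takai–Lombardo methylenation converts the hindered, enolisable enone carbonyl into the exocyclic C9=C11 alkene without attacking the acetate.

**Step 14**
Reactants: 19 7,9(11)-diene
Product: 21 3-acetoxy-4,4,8,10-tetramethyl-9-(hydroxymethyl)-trans-octal-7-ene (C11 on C9 cis to the C10 methyl, H9 trans to it), via alkylborane 20 (not isolated)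
Conditions: 9-BBN, THF, 0 °C to rt; then NaBO3·4H2O, H2O, rt
Reagents that add atoms: sodium perborate, [Na+].[O-]OB=O
Why: Hydroboration–oxidation: 9-BBN should add to the less hindered exocyclic alkene with boron on C11 and hydrogen delivered to C9 from the face opposite the C10 methyl, which sets C9, and perborate oxidises the C–B bond with retention under conditions mild enough for the acetate.

**Step 15**
Reactants: 21 primary alcohol (C11–OH)
Product: 22 3-acetoxy-4,4,8,10-tetramethyl-trans-octal-7-ene-9-carbaldehyde (C11 aldehyde, C9 as in 21)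
Conditions: Dess–Martin periodinane, NaHCO3, CH2Cl2, 0 °C
Reagents that add atoms: none
Why: Dess–Martin oxidation gives the β,γ-unsaturated aldehyde under buffered, non-basic conditions, so C9 should not epimerise and the double bond should not move into conjugation.

**Step 16**
Reactants: 22 C11 aldehyde; 23 2-(2-methylallyl)-4,4,5,5-tetramethyl-1,3,2-dioxaborolane
Product: 24 (11S)-3-acetoxy-11-hydroxy homoallylic alcohol carrying CH2C(CH3)=CH2 on C11
Conditions: 23, (S)-TRIP (cat.), toluene, −30 °C; aq. NaHCO3
Reagents that add atoms: none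
Why: Chiral phosphoric acid-catalysed allylboration through a closed chair-like transition state, with the catalyst enantiomer chosen to override the intrinsic bias of C9, should set C11 as S.

**Step 17**
Reactants: 24 homoallylic alcohol; 25 (Z)-but-2-ene-1,4-diyl diacetate
Product: 26 (3R,5S,9R,10R,11S,13E)-11-hydroxylabda-7,13-diene-3,15-diyl diacetate
Conditions: 25 (excess), second-generation Hoveyda–Grubbs catalyst (cat.), CH2Cl2, 40 °C
Reagents that add atoms: none
Why: Olefin cross-metathesis between the 1,1-disubstituted alkene and the allylic acetate partner forms the trisubstituted C13=C14 bond with the E isomer favoured thermodynamically, while the hindered ring alkene should not take part, and any Z isomer is removed by chromatography.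

**Compound list**
1 | 2-methylcyclohexane-1,3-dione | CC1C(=O)CCCC1=O | starting material
2 | tert-butyl acrylate | C=CC(=O)OC(C)(C)C | starting material
3 | tert-butyl 3-(1-methyl-2,6-dioxocyclohexyl)propanoate | CC1(CCC(=O)OC(C)(C)C)C(=O)CCCC1=O | intermediate
4 | tert-butyl 3-[(1S,2S)-2-hydroxy-1-methyl-6-oxocyclohexyl]propanoate | CC(C)(C)OC(=O)CC[C@]1(C)C(=O)CCC[C@@H]1O | intermediate
5 | tert-butyl 3-[(1S,2S)-2-benzyloxy-1-methyl-6-oxocyclohexyl]propanoate | CC(C)(C)OC(=O)CC[C@]1(C)C(=O)CCC[C@@H]1OCc1ccccc1 | intermediate
6 | potassium enolate of 5 (C5–OK, C5=C6; not isolated) | CC(C)(C)OC(=O)CC[C@]1(C)C([O-])=CCC[C@@H]1OCc1ccccc1.[K+] | intermediate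
7 | tert-butyl 3-[(1S,6S)-6-benzyloxy-1-methyl-2-(trifluoromethylsulfonyloxy)cyclohex-2-en-1-yl]propanoate | CC(C)(C)OC(=O)CC[C@]1(C)C(OS(=O)(=O)C(F)(F)F)=CCC[C@@H]1OCc1ccccc1 | intermediate
8 | methyl 2-bromo-2-methylpropanoate | COC(=O)C(C)(C)Br | starting material
9 | methyl 2-(bromozincio)-2-methylpropanoate (zinc enolate; not isolated) | COC(=O)C(C)(C)[Zn]Br | intermediate
10 | coupled diester: 7 with C(CH3)2CO2CH3 on C5 in place of the triflate (not isolated) | CC(C)(C)OC(=O)CC[C@]1(C)C(C(C)(C)C(=O)OC)=CCC[C@@H]1OCc1ccccc1 | intermediate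
11 | tert-butyl 9-benzyloxy-4,4,10-trimethyl-3-oxo-Δ5-octalin-2-carboxylate (C2 epimers) | CC(C)(C)OC(=O)C1C[C@]2(C)C(=CCC[C@@H]2OCc2ccccc2)C(C)(C)C1=O | intermediate
12 | 9-benzyloxy-4,4,10-trimethyl-Δ5-octalin-3-one | CC1(C)C(=O)CC[C@]2(C)C1=CCC[C@@H]2OCc1ccccc1 | intermediate
13 | (3R)-9-benzyloxy-4,4,10-trimethyl-Δ5-octalin-3-ol (3-OH cis to the C10 methyl) | CC1(C)[C@H](O)CC[C@]2(C)C1=CCC[C@@H]2OCc1ccccc1 | intermediate
14 | (3R)-9-benzyloxy-4,4,10-trimethyl-Δ5-octalin-3-yl acetate | CC1(C)[C@H](OC(C)=O)CC[C@]2(C)C1=CCC[C@@H]2OCc1ccccc1 | intermediate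
15 | 3-acetoxy-4,4,10-trimethyl-trans-decalin-9-ol (H5 trans to the C10 methyl) | CC1(C)[C@H](OC(C)=O)CC[C@]2(C)[C@@H]1CCC[C@@H]2O | intermediate
16 | 3-acetoxy-4,4,10-trimethyl-trans-decalin-9-one | CC1(C)[C@H](OC(C)=O)CC[C@]2(C)[C@@H]1CCCC2=O | intermediate
17 | 3-acetoxy-4,4,10-trimethyl-8-methylene-trans-decalin-9-one | CC1(C)[C@H](OC(C)=O)CC[C@]2(C)[C@@H]1CCC(=C)C2=O | intermediate
18 | 3-acetoxy-4,4,8,10-tetramethyl-trans-octal-7-en-9-one | CC1(C)[C@H](OC(C)=O)CC[C@]2(C)[C@@H]1CC=C(C)C2=O | intermediate
19 | 3-acetoxy-4,4,8,10-tetramethyl-9-methylene-trans-octal-7-ene | CC1(C)[C@H](OC(C)=O)CC[C@]2(C)[C@@H]1CC=C(C)C2=C | intermediate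
20 | B-alkyl-9-BBN adduct of 19 (boron on C11; not isolated) | CC1(C)[C@H](OC(C)=O)CC[C@]2(C)[C@@H]1CC=C(C)[C@H]2CB1C2CCCC1CCC2 | intermediate
21 | 3-acetoxy-4,4,8,10-tetramethyl-9-(hydroxymethyl)-trans-octal-7-ene (C11 cis to the C10 methyl) | CC1(C)[C@H](OC(C)=O)CC[C@]2(C)[C@@H]1CC=C(C)[C@H]2CO | intermediate
22 | 3-acetoxy-4,4,8,10-tetramethyl-trans-octal-7-ene-9-carbaldehyde | CC1(C)[C@H](OC(C)=O)CC[C@]2(C)[C@@H]1CC=C(C)[C@H]2C=O | intermediate
23 | 2-(2-methylallyl)-4,4,5,5-tetramethyl-1,3,2-dioxaborolane | CC(=C)CB1OC(C)(C)C(C)(C)O1 | starting material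
24 | (11S)-homoallylic alcohol with CH2C(CH3)=CH2 on C11 | CC1(C)[C@H](OC(C)=O)CC[C@]2(C)[C@@H]1CC=C(C)[C@H]2[C@@H](O)CC(C)=C | intermediate
25 | (Z)-but-2-ene-1,4-diyl diacetate | CC(=O)OC/C=C\COC(C)=O | starting material
26 | (3R,5S,9R,10R,11S,13E)-11-hydroxylabda-7,13-diene-3,15-diyl diacetate | CC(=O)OC/C=C(\C)C[C@H](O)[C@@H]1C(C)=CC[C@@H]2C(C)(C)[C@H](OC(C)=O)CC[C@]21C | target

**Step count and risks**
Total step count: 17. Longest linear sequence: 17 steps (1 to 26).

Steps most likely to fail:

1. Step 5. Reductive elimination at the congested C4–C5 junction may stall, so that protodetriflation of 7 outruns coupling. Fallback: the bond is made at the ketone stage. From ketone 5, Reformatsky addition of zinc enolate 9 (THF, reflux) to the C5 carbonyl should give tert-butyl 3-[6-benzyloxy-2-hydroxy-2-(1-methoxy-2-methyl-1-oxopropan-2-yl)-1-methylcyclohexyl]propanoate F1. Dehydration with SOCl2 and pyridine at 0 °C can occur only toward C6 and should give coupled diester 10, where the route is rejoined (KOt-Bu then closes ring A to 11 as in step 5).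

2. Step 9. Hydrogen uptake at the hindered trisubstituted C5=C6 bond may be slow, and double-bond migration on the metal surface may erode facial selectivity. Fallback: from acetate 14, radical hydrogen-atom-transfer hydrogenation (Mn(dpm)3, PhSiH3, t-BuOOH, i-PrOH, rt) is used instead of surface addition. The tertiary C5 radical should be quenched to the thermodynamically preferred 3-acetoxy-9-benzyloxy-4,4,10-trimethyl-trans-decalin F2. Hydrogenolysis (H2 1 atm, Pd/C, EtOAc) then removes the benzyl group and rejoins the route at 15.

3. Step 17. Forming a trisubstituted double bond by cross-metathesis may give incomplete E/Z control and low conversion. Fallback: the alkene is built with defined geometry from aldehyde 22. Propargylation with allenylboronic acid pinacol ester and (S)-TRIP should give the (11S)-homopropargylic alcohol F3. Zirconium-catalysed carboalumination (AlMe3, Cp2ZrCl2, CH2Cl2, −20 °C), then I2, should give the (E)-alkenyl iodide F4 by syn addition. Stille coupling with Bu3SnCH2OH (Pd(PPh3)4, dioxane, 90 °C) should give the 11,15-diol F5 with retention. Selective acetylation of the primary allylic hydroxyl (Ac2O, 2,4,6-collidine, CH2Cl2, −20 °C) rejoins the route at 26.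

**Further compounds**
F1 | step 5 | tert-butyl 3-[6-benzyloxy-2-hydroxy-2-(1-methoxy-2-methyl-1-oxopropan-2-yl)-1-methylcyclohexyl]propanoate (C10 and C9 as in 5; C5 carbinol epimers) | CC(C)(C)OC(=O)CC[C@]1(C)C(O)(C(C)(C)C(=O)OC)CCC[C@@H]1OCc1ccccc1
F2 | step 9 | 3-acetoxy-9-benzyloxy-4,4,10-trimethyl-trans-decalin | CC1(C)[C@H](OC(C)=O)CC[C@]2(C)[C@@H]1CCC[C@@H]2OCc1ccccc1
F3 | step 17 | (11S)-homopropargylic alcohol with CH2C≡CH on C11 | CC1(C)[C@H](OC(C)=O)CC[C@]2(C)[C@@H]1CC=C(C)[C@H]2[C@@H](O)CC#C
F4 | step 17 | (11S,13E)-alkenyl iodide with CH2C(CH3)=CHI on C11 | CC1(C)[C@H](OC(C)=O)CC[C@]2(C)[C@@H]1CC=C(C)[C@H]2[C@@H](O)C/C(C)=C/I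
F5 | step 17 | (11S,13E)-3-acetoxylabda-7,13-diene-11,15-diol | CC1(C)[C@H](OC(C)=O)CC[C@]2(C)[C@@H]1CC=C(C)[C@H]2[C@@H](O)C/C(C)=C/CO
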